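**Retrosynthetic overview**
- The target is opened at its esters: the C4 hemisuccinate comes from succinic anhydride, and the two caffeates from caffeic acid acetonide (catechol + acrylic acid, Heck). Three acetonides fall in one final acid step.
- The C4 carbinol comes from a late ketone reduction. The C3 and C5 oxygens come from a twofold L-proline/nitrosobenzene aminoxylation of an achiral 4,4-disubstituted cyclohexanone.
- Key disconnection: both C1–C2 and C1–C6 bonds are made in one radical [5+1] annulation of glycolic acid acetonide (C–H donor) with divinyl ketone (decatungstate hydrogen-atom transfer, Giese addition, 6-endo radical closure).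
- Ring order: the cyclohexane is the only skeletal ring built (step 1), spiro on the preformed dioxolanone. The arenes come intact from catechol.

Assumption: the SMILES is read as 3,5-di-O-caffeoyl-4-O-succinoylquinic acid of the natural series [(3R,5R); 1-OH, 3-O and 4-O on one ring face], and 1,5-dichloropentan-3-one is taken as the commercial, bench-stable source of divinyl ketone.

Locants in the spiro intermediates: C5 is the spiro carbon (quinic C1), C8 the ketone or carbinol carbon (quinic C4), and C7/C9 are quinic C3/C5.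

**Route**

Step 1
Reactants: 1 2,2-dimethyl-1,3-dioxolan-4-one; 2 1,5-dichloropentan-3-one
Product: 5 2,2-dimethyl-1,3-dioxaspiro[4.5]decane-4,8-dione, via divinyl ketone 3 (not isolated), via open-chain Giese adduct 4 (not isolated)
Conditions: 2 (1.2 equiv), K2CO3 (2.5 equiv), MeCN, rt, 3 h, filter; then 1 (1.0 equiv), (nBu4N)4[W10O32] (2 mol %), MeCN (0.02 M), 390 nm LEDs, N2, rt, 24 h
Reagents that add atoms: none
Why: Proposed new method: a radical [5+1] annulation in which photoexcited decatungstate abstracts the captodative C5–H of 1 (the only weak, α-oxygenated C–H present), the dioxolanonyl radical adds to the β-carbon of 3 (Giese addition) and back hydrogen transfer gives 4, whose tertiary, weaker C–H is abstracted in turn so that the radical closes 6-endo-trig on the remaining vinyl ketone (5-exo would have to attack the α-carbon) before the α-keto radical is reduced to achiral 5, so no stereocentre is at stake; the closest known reaction types are decatungstate-photocatalysed hydroalkylation of enones with α-oxy C–H donors, conjugate additions of 1,3-dioxolan-4-on-5-yl radicals and 6-endo radical closures onto vinyl ketones.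

Step 2
Reactants: 5 2,2-dimethyl-1,3-dioxaspiro[4.5]decane-4,8-dione
Product: 7 (7R,9R)-7,9-bis(anilinooxy)-2,2-dimethyl-1,3-dioxaspiro[4.5]decane-4,8-dione, via mono(anilinooxy) ketone 6 (not isolated)
Conditions: L-proline (30 mol %), PhNO (3.0 equiv, syringe pump, 12 h), DMF, 0 °C, 24 h
Reagents that add atoms: nitrosobenzene, O=Nc1ccccc1
Why: Twofold proline-catalysed α-aminoxylation (O-selective nitroso aldol through the enamine), in which the carboxylic acid of L-proline steers nitrosobenzene to the same enamine face both times and so sets R at each α-carbon (trans product); both C5 epimers of 6 converge because C5 is not stereogenic in 7, and the double catalyst control pushes the minor enantiomer into separable cis diastereomers.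

Step 3
Reactants: 7 (7R,9R)-7,9-bis(anilinooxy)-2,2-dimethyl-1,3-dioxaspiro[4.5]decane-4,8-dione
Product: 8 (7R,9R)-7,9-dihydroxy-2,2-dimethyl-1,3-dioxaspiro[4.5]decane-4,8-dione
Conditions: H2 (1 atm), 10% Pd/C, EtOAc, rt, 2 h
Reagents that add atoms: none
Why: Hydrogenolysis of the weak N–O bonds frees both hydroxyls under neutral conditions that do not enolise the α-hydroxy ketone, so the two stereocentres are untouched and the ketone and dioxolanone survive.

Step 4
Reactants: 9 catechol
Product: 10 2,2-dimethyl-1,3-benzodioxole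
Conditions: 2,2-dimethoxypropane (1.5 equiv), TsOH·H2O (2 mol %), toluene, reflux, MeOH removed over 4 Å MS
Reagents that add atoms: 2,2-dimethoxypropane, COC(C)(C)OC
Why: Acid-catalysed transketalisation driven by removal of methanol protects both phenols in one acetonide that later falls under the same acid as the dioxolanone.

Step 5
Reactants: 10 2,2-dimethyl-1,3-benzodioxole
Product: 11 5-bromo-2,2-dimethyl-1,3-benzodioxole
Conditions: NBS (1.05 equiv), MeCN, 0 °C to rt
Reagents that add atoms: N-bromosuccinimide, O=C1CCC(=O)N1Br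
Why: Electrophilic aromatic bromination occurs para to a ring oxygen, the only unhindered activated position, under non-acidic conditions that keep the acetonide.

Step 6
Reactants: 11 5-bromo-2,2-dimethyl-1,3-benzodioxole; 12 acrylic acid
Product: 13 (E)-3-(2,2-dimethyl-1,3-benzodioxol-5-yl)prop-2-enoic acid
Conditions: 12 (1.5 equiv), Pd(OAc)2 (2 mol %), P(o-tol)3 (4 mol %), Et3N (3 equiv), DMF, 100 °C; aq. citric acid work-up
Reagents that add atoms: none
Why: Heck reaction of the aryl bromide with acrylic acid gives the E-cinnamic acid through syn carbopalladation and syn β-hydride elimination.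

Step 7
Reactants: 8 (7R,9R)-7,9-dihydroxy-2,2-dimethyl-1,3-dioxaspiro[4.5]decane-4,8-dione; 13 (E)-3-(2,2-dimethyl-1,3-benzodioxol-5-yl)prop-2-enoic acid
Product: 14 (7R,9R)-2,2-dimethyl-4,8-dioxo-1,3-dioxaspiro[4.5]decane-7,9-diyl bis[(E)-3-(2,2-dimethyl-1,3-benzodioxol-5-yl)prop-2-enoate]
Conditions: 13 (2.3 equiv), DCC (2.5 equiv), DMAP (0.2 equiv), CH2Cl2, 0 °C
Reagents that add atoms: none
Why: Steglich esterification acylates the only two free hydroxyls (the tertiary oxygen and the acid are locked in the dioxolanone, and the future 4-O is still a ketone), and low temperature with catalytic DMAP limits enolisation of the α-acyloxy ketone.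

Step 8
Reactants: 14 (7R,9R)-2,2-dimethyl-4,8-dioxo-1,3-dioxaspiro[4.5]decane-7,9-diyl bis[(E)-3-(2,2-dimethyl-1,3-benzodioxol-5-yl)prop-2-enoate]
Product: 15 (7R,9R)-8-hydroxy-2,2-dimethyl-4-oxo-1,3-dioxaspiro[4.5]decane-7,9-diyl bis[(E)-3-(2,2-dimethyl-1,3-benzodioxol-5-yl)prop-2-enoate] (8-OH on the face of ring oxygen O1 and of one ester; the other ester and the lactone carbonyl on the opposite face)
Conditions: NaBH4 (1.0 equiv), CeCl3·7H2O (1.1 equiv), THF/MeOH 2:1, −78 °C; AcOH quench at −78 °C
Reagents that add atoms: none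
Why: Luche-type hydride reduction in which axial delivery to the favoured chair (small ring oxygen O1 axial, lactone carbonyl equatorial), anti to the axial α-acyloxy group (Felkin–Anh and torsional control), gives the equatorial 8-OH cis to O1, which sets the quinic C4 centre relative to C1 (estimated from conformer energies at about 5:1, the C8 epimer from the minor chair being removed by chromatography), while the enoates and the dioxolanone are untouched at −78 °C and the cold acidic quench prevents acyl migration.

Step 9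
Reactants: 15 the 8-hydroxy bis-ester of step 8; 16 succinic anhydride
Product: 17 4-{[(7R,9R)-7,9-bis{[(E)-3-(2,2-dimethyl-1,3-benzodioxol-5-yl)prop-2-enoyl]oxy}-2,2-dimethyl-4-oxo-1,3-dioxaspiro[4.5]decan-8-yl]oxy}-4-oxobutanoic acid (configuration at C5 and C8 as in 15)
Conditions: 16 (3 equiv), DMAP (0.3 equiv), pyridine/CH2Cl2 1:2, rt
Reagents that add atoms: none
Why: DMAP-catalysed ring-opening acylation by the anhydride esterifies the only free hydroxyl and delivers the hemisuccinate directly as the free acid, without alkoxide formation that would move the neighbouring caffeates.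

Step 10
Reactants: 17 the hemisuccinate of step 9
Product: 18 3,5-di-O-caffeoyl-4-O-succinoylquinic acid, (3R,5R)-4-(3-carboxypropanoyloxy)-3,5-bis{[(E)-3-(3,4-dihydroxyphenyl)prop-2-enoyl]oxy}-1-hydroxycyclohexane-1-carboxylic acid (1-OH, 3-O and 4-O on one face)
Conditions: TFA/H2O 9:1, 0 °C to rt, 2 h; evaporate, reversed-phase HPLC
Reagents that add atoms: none
Why: Acid hydrolysis of the three acetonides (two catechol ketals and the dioxolanone) unmasks the catechols, the tertiary alcohol and the C1 acid in one operation, under conditions where ester hydrolysis and acyl migration are slow, so no stereocentre is touched.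

**Compound list**
1 | 2,2-dimethyl-1,3-dioxolan-4-one (glycolic acid acetonide) | CC1(C)OCC(=O)O1 | starting material
2 | 1,5-dichloropentan-3-one | ClCCC(=O)CCCl | starting material
3 | penta-1,4-dien-3-one (divinyl ketone), formed in the flask | C=CC(=O)C=C | intermediate
4 | 2,2-dimethyl-5-(3-oxopent-4-en-1-yl)-1,3-dioxolan-4-one (racemic), formed in the flask | CC1(C)OC(CCC(=O)C=C)C(=O)O1 | intermediate
5 | 2,2-dimethyl-1,3-dioxaspiro[4.5]decane-4,8-dione (achiral) | CC1(C)OC(=O)C2(CCC(=O)CC2)O1 | intermediate
6 | (R)-mono(anilinooxy) ketone, 7-(anilinooxy)-2,2-dimethyl-1,3-dioxaspiro[4.5]decane-4,8-dione (both C5 epimers), formed in the flask | CC1(C)OC(=O)C2(CCC(=O)[C@H](ONc3ccccc3)C2)O1 | intermediate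
7 | (7R,9R)-7,9-bis(anilinooxy)-2,2-dimethyl-1,3-dioxaspiro[4.5]decane-4,8-dione (trans) | CC1(C)OC(=O)C2(C[C@@H](ONc3ccccc3)C(=O)[C@H](ONc3ccccc3)C2)O1 | intermediate
8 | (7R,9R)-7,9-dihydroxy-2,2-dimethyl-1,3-dioxaspiro[4.5]decane-4,8-dione (trans) | CC1(C)OC(=O)C2(C[C@@H](O)C(=O)[C@H](O)C2)O1 | intermediate
9 | catechol | Oc1ccccc1O | starting material
10 | 2,2-dimethyl-1,3-benzodioxole | CC1(C)Oc2ccccc2O1 | intermediate
11 | 5-bromo-2,2-dimethyl-1,3-benzodioxole | CC1(C)Oc2ccc(Br)cc2O1 | intermediate
12 | acrylic acid | C=CC(=O)O | starting material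
13 | (E)-3-(2,2-dimethyl-1,3-benzodioxol-5-yl)prop-2-enoic acid (caffeic acid acetonide) | CC1(C)Oc2ccc(/C=C/C(=O)O)cc2O1 | intermediate
14 | (7R,9R)-2,2-dimethyl-4,8-dioxo-1,3-dioxaspiro[4.5]decane-7,9-diyl bis[(E)-3-(2,2-dimethyl-1,3-benzodioxol-5-yl)prop-2-enoate] | CC1(C)OC(=O)C2(C[C@@H](OC(=O)/C=C/c3ccc4OC(C)(C)Oc4c3)C(=O)[C@H](OC(=O)/C=C/c3ccc4OC(C)(C)Oc4c3)C2)O1 | intermediate
15 | (7R,9R)-8-hydroxy-2,2-dimethyl-4-oxo-1,3-dioxaspiro[4.5]decane-7,9-diyl bis[(E)-3-(2,2-dimethyl-1,3-benzodioxol-5-yl)prop-2-enoate], 8-OH cis to O1 | CC1(C)OC(=O)[C@@]2(C[C@@H](OC(=O)/C=C/c3ccc4OC(C)(C)Oc4c3)[C@@H](O)[C@H](OC(=O)/C=C/c3ccc4OC(C)(C)Oc4c3)C2)O1 | intermediate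
16 | succinic anhydride | O=C1CCC(=O)O1 | starting material
17 | 8-O-(3-carboxypropanoyl) derivative of 15 (hemisuccinate, tris-acetonide of the target) | CC1(C)OC(=O)[C@@]2(C[C@@H](OC(=O)/C=C/c3ccc4OC(C)(C)Oc4c3)[C@@H](OC(=O)CCC(=O)O)[C@H](OC(=O)/C=C/c3ccc4OC(C)(C)Oc4c3)C2)O1 | intermediate
18 | 3,5-di-O-caffeoyl-4-O-succinoylquinic acid | O=C(O)CCC(=O)O[C@H]1[C@H](OC(=O)/C=C/c2ccc(O)c(O)c2)C[C@](O)(C(=O)O)C[C@H]1OC(=O)/C=C/c1ccc(O)c(O)c1 | target

**Step count**
Total: 10 steps. Longest linear sequence: 7 steps (1, 2, 3, 7, 8, 9, 10; the catechol branch 4, 5, 6, 7, 8, 9, 10 is equally long).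

**Steps most likely to fail, with fallbacks**

Step 1 (radical [5+1] annulation). Hydrogen abstraction from the secondary C–H of 1 may be slow, and open-chain 2:1 adducts or enone oligomers may compete with ring closure. The fallback sets out from 1 and comes back at 5. Compound 1 is brominated (NBS, AIBN, PhCF3, 80 °C) to 5-bromo-2,2-dimethyl-1,3-dioxolan-4-one F1, which is used crude. Halogen-atom abstraction ((Me3Si)3SiH, Et3B/air, toluene, 0 °C) in the presence of a threefold excess of 3 (from 2 and K2CO3 as before) generates the same dioxolanonyl radical without any C–H abstraction and gives 4, which is now isolated. Compound 4 alone is then irradiated with (nBu4N)4[W10O32] at 0.005 M in MeCN. Only its weak tertiary C–H can be abstracted and no intermolecular partner is present, so the 6-endo closure gives 5.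

Step 7 (double esterification). The axial hydroxyl may acylate sluggishly, and the α-acyloxy ketone may epimerise under DMAP. The fallback sets out from 8 and comes back at 14. Compound 8 is acylated with the small, fast electrophile acryloyl chloride (2.6 equiv, pyridine, CH2Cl2, −30 °C) to (7R,9R)-2,2-dimethyl-4,8-dioxo-1,3-dioxaspiro[4.5]decane-7,9-diyl di(prop-2-enoate) F2. The aryl groups are then attached by a twofold room-temperature Heck reaction with bromide 11 (2.5 equiv), using Pd2(dba)3 as the zerovalent palladium source, P(t-Bu)3 and Cy2NMe in dioxane, which gives 14. Step 6 is not needed in this variant.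

Step 8 (facial selectivity of the ketone reduction). The two ketone faces differ only through the remote C5 substituents, so the ratio depends on a conformer preference of roughly 1 kcal/mol. The fallback sets out from 14 and comes back at 18. The dioxolanone alone is hydrolysed (AcOH/H2O/THF 3:1:1, 40 °C; the aryl acetonides need stronger acid) to (3R,5R)-3,5-bis{[(E)-3-(2,2-dimethyl-1,3-benzodioxol-5-yl)prop-2-enoyl]oxy}-1-hydroxy-4-oxocyclohexane-1-carboxylic acid F3. In its carboxylate form the large CO2− group is firmly equatorial and the axial 1-OH is hydrogen-bonded to the syn-axial acyloxy oxygen, so the chair is locked. Reduction with NaBH4 (2.5 equiv, THF/MeOH, −40 °C) then delivers hydride from the carboxyl face, helped by any carboxylate-bound borohydride, and gives the 1,4-cis hydroxy acid F4 (3,5-bis-O-(caffeoyl acetonide)quinic acid). Succinic anhydride/DMAP/pyridine converts F4 to the 4-O-hemisuccinate F5, and TFA/H2O 9:1 removes the two catechol acetonides to give 18.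

**Further compounds**
F1 | step 1 | 5-bromo-2,2-dimethyl-1,3-dioxolan-4-one (racemic) | CC1(C)OC(Br)C(=O)O1
F2 | step 7 | (7R,9R)-2,2-dimethyl-4,8-dioxo-1,3-dioxaspiro[4.5]decane-7,9-diyl di(prop-2-enoate) | CC1(C)OC(=O)C2(C[C@@H](OC(=O)C=C)C(=O)[C@H](OC(=O)C=C)C2)O1
F3 | step 8 | (3R,5R)-3,5-bis{[(E)-3-(2,2-dimethyl-1,3-benzodioxol-5-yl)prop-2-enoyl]oxy}-1-hydroxy-4-oxocyclohexane-1-carboxylic acid | OC(=O)C1(O)C[C@@H](OC(=O)/C=C/c2ccc3OC(C)(C)Oc3c2)C(=O)[C@H](OC(=O)/C=C/c2ccc3OC(C)(C)Oc3c2)C1
F4 | step 8 | (3R,5R)-3,5-bis{[(E)-3-(2,2-dimethyl-1,3-benzodioxol-5-yl)prop-2-enoyl]oxy}-1,4-dihydroxycyclohexane-1-carboxylic acid (1-OH, 3-O and 4-OH on one face) | OC(=O)[C@]1(O)C[C@@H](OC(=O)/C=C/c2ccc3OC(C)(C)Oc3c2)[C@@H](O)[C@H](OC(=O)/C=C/c2ccc3OC(C)(C)Oc3c2)C1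
F5 | step 8 | (3R,5R)-4-(3-carboxypropanoyloxy)-3,5-bis{[(E)-3-(2,2-dimethyl-1,3-benzodioxol-5-yl)prop-2-enoyl]oxy}-1-hydroxycyclohexane-1-carboxylic acid (1-OH, 3-O and 4-O on one face) | OC(=O)[C@]1(O)C[C@@H](OC(=O)/C=C/c2ccc3OC(C)(C)Oc3c2)[C@@H](OC(=O)CCC(=O)O)[C@H](OC(=O)/C=C/c2ccc3OC(C)(C)Oc3c2)C1
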